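**Target:** germacranolide numbering is used throughout (C1–C10 ring, C11–C13 lactone/methylene, C14 = 10-Me, C15 = 4-Me). Read from the SMILES, the target is 2S,3S,4Z,6R,7R,8R,10S with a 6,7-trans lactone and a (Z)-2-methylbut-2-enoate (angelate) at O-8.

**Assumptions:** 2-bromo-3-methylfuran is taken as a catalogue item (otherwise one step from 3-methylfuran and NBS). The route is a paper proposal; nothing here has been run.

## Retrosynthetic overview

1. Target ⇐ 8-O-angeloylation and 2-O-desilylation of the bicyclic hydroxy-lactone 15.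
2. Ten-membered ring and α-methylene-γ-lactone are formed together by an intramolecular Cr-mediated Barbier allylation/lactonisation (C6–C7 bond) of bromide/masked Z-enal 14.
3. The THF hemiketal (C3–O–C10) and the Z-C4=C5–C6 enal come from oxidative opening of a 2,3-disubstituted furan trapped by the C10 tertiary OH. Ring order: THF ketal first, then carbocycle and lactone in one step.
4. The bromomethyl-enoate (C7, C11–C13) comes from a ynoate by hydroalumination/CH2O trapping; the C2 and C8 carbinols come from two Noyori transfer hydrogenations.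
5. The backbone is (R)-mevalonolactone (C10 stereocentre; C1, C2, C8, C9, C14), opened first by 2-lithio-3-methylfuran and, after relactonisation, by lithiated triethyl orthopropiolate.

## Forward route

**Step 1**
Reactants: 1, 2-bromo-3-methylfuran; 2, (R)-mevalonolactone
Product: 3, (3R)-3,5-dihydroxy-3-methyl-1-(3-methylfuran-2-yl)pentan-1-one
Conditions: 1, n-BuLi, THF, −78 °C; then Li-alkoxide of 2 (LiHMDS, 1 eq), −78 °C; AcOH quench
Reagents that add atoms: none
Why: Br/Li exchange then acyl substitution on the lactone (the tetrahedral intermediate survives at −78 °C, so mono-addition); C10 comes unchanged from the chiral pool.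

**Step 2**
Reactants: 3
Product: 4, (1S,3R)-3-methyl-1-(3-methylfuran-2-yl)pentane-1,3,5-triol
Conditions: RuCl[(S,S)-TsDPEN](p-cymene) 1 mol%, HCO2H/Et3N 5:2, CH2Cl2, rt
Reagents that add atoms: none
Why: Noyori asymmetric transfer hydrogenation of a heteroaryl ketone; the (S,S)-catalyst gives the (S)-carbinol (same sense as acetophenone), setting C2 by reagent control.

**Step 3**
Reactants: 4
Product: 5, (4S,6S)-4-hydroxy-4-methyl-6-(3-methylfuran-2-yl)oxan-2-one
Conditions: Cu(MeCN)4OTf, bpy, TEMPO, NMI (5 mol% each), air, MeCN, rt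
Reagents that add atoms: none
Why: Primary-selective aerobic oxidative lactonisation of the 1,5-diol (aldehyde → lactol → lactone); it masks O-2 as the lactone oxygen and activates C8 as an acyl carbon.

**Step 4**
Reactants: 5; 6, 3,3,3-triethoxyprop-1-yne
Product: 7, (6S,8S)-1,1,1-triethoxy-6,8-dihydroxy-6-methyl-8-(3-methylfuran-2-yl)oct-2-yn-4-one
Conditions: 6 (2.3 eq), n-BuLi, THF, −78 °C; then 5, −78 → −40 °C; NH4Cl
Reagents that add atoms: none (besides 6)
Why: Acetylide addition to a lactone gives the ynone; the orthoester is a base-stable propiolate equivalent supplying C7, C11 and C12.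

**Step 5**
Reactants: 7
Product: 8, (6S,8S)-8-[(tert-butyldimethylsilyl)oxy]-1,1,1-triethoxy-6-hydroxy-6-methyl-8-(3-methylfuran-2-yl)oct-2-yn-4-one
Conditions: TBSCl, imidazole, DMF, rt
Reagents that add atoms: TBSCl, CC(C)(C)[Si](C)(C)Cl
Why: Silylation of the secondary C2-OH only (the tertiary OH is inert); this blocks Achmatowicz ring expansion later.

**Step 6**
Reactants: 8
Product: 9, ethyl (4R,6R,8S)-8-[(tert-butyldimethylsilyl)oxy]-4,6-dihydroxy-6-methyl-8-(3-methylfuran-2-yl)oct-2-ynoate
Conditions: Ru[(R,R)-TsDPEN](p-cymene) 2 mol%, i-PrOH, rt; then 0.5 M aq. NaHSO4/THF, 0 °C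
Reagents that add atoms: water, O (orthoester → ethyl ester)
Why: Noyori transfer hydrogenation of an ynone, in which the alkynyl group plays the aryl role, so the (R,R)-catalyst gives the (R)-propargylic alcohol (C8); the acidic work-up unmasks the ester.

**Step 7**
Reactants: 9
Product: 10, ethyl (4R,6R,8S)-8-[(tert-butyldimethylsilyl)oxy]-6-hydroxy-6-methyl-8-(3-methylfuran-2-yl)-4-[(triethylsilyl)oxy]oct-2-ynoate
Conditions: TESCl, imidazole, CH2Cl2, 0 °C
Reagents that add atoms: TESCl, CC[Si](CC)(CC)Cl
Why: Silylation of the propargylic OH; an ether at O-8 avoids butenolide formation, 1,4-elimination from the later allyl-metal, and is removable beside TBS.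

**Step 8**
Reactants: 10; 11, paraformaldehyde
Product: 12, ethyl (2Z,4R,6R,8S)-8-[(tert-butyldimethylsilyl)oxy]-6-hydroxy-2-(hydroxymethyl)-6-methyl-8-(3-methylfuran-2-yl)-4-[(triethylsilyl)oxy]oct-2-enoate
Conditions: i-Bu2AlH (2.2 eq; 1 eq is consumed by the tertiary OH), NMO, THF, 0 °C; then (CH2O)n, 0 °C → rt
Reagents that add atoms: formaldehyde, C=O
Why: Conjugate syn-hydroalumination of the ynoate (Tsuda/Ramachandran vinylalumination) puts H on C7 and Al on C11; aldol trapping with CH2O installs C13 and gives the 2Z enoate.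

**Step 9**
Reactants: 12
Product: 13, ethyl (2E,4R,6R,8S)-2-(bromomethyl)-8-[(tert-butyldimethylsilyl)oxy]-6-hydroxy-6-methyl-8-(3-methylfuran-2-yl)-4-[(triethylsilyl)oxy]oct-2-enoate
Conditions: CBr4, PPh3, 2,6-lutidine, CH2Cl2, −20 °C
Reagents that add atoms: CBr4, BrC(Br)(Br)Br
Why: Appel bromination of the primary allylic alcohol; the tertiary OH and silyl ethers do not react at −20 °C.

**Step 10**
Reactants: 13
Product: 14, ethyl (2E,4R)-2-(bromomethyl)-5-[(2R,4S)-4-[(tert-butyldimethylsilyl)oxy]-7-hydroxy-2,9-dimethyl-1,6-dioxaspiro[4.4]non-8-en-2-yl]-4-[(triethylsilyl)oxy]pent-2-enoate (epimers at the spiro and lactol carbons)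
Conditions: NBS (1.05 eq), NaHCO3, THF/H2O 4:1, 0 °C
Reagents that add atoms: water, O
Why: Achmatowicz-type oxidative furan opening to the Z-4-oxo-2-enal, trapped by the C10-OH as the spiroketal lactol; this forms the C3–O–C10 ring, protects C3, and fixes the 4Z geometry from the furan.

**Step 11**
Reactants: 14
Product: 15, 2-O-TBS-8-O-desangeloyl target (bicyclic 6,12-olide with free 8-OH and 3-OH)
Conditions: CrCl2 (8 eq), THF/DMF 4:1, rt, syringe-pump addition to 2 mM; then 1 M HCl/THF 1:4, 0 °C
Reagents that add atoms: none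
Why: Intramolecular Nozaki–Hiyama (Barbier-type) allylation of the lactol-masked aldehyde followed by lactonisation. The E-type allylchromium (C8 trans to CH2Cr) in a chair transition state should give the anti adduct, i.e. the 6,7-trans lactone. Attack at C7 anti to the C9 chain with C8–H in the alkene plane (A1,3 strain) gives the 7R/8R relationship. The C3 hemiketal configuration is dictated by the bridge, and the acid stage completes lactonisation and removes TES.

**Step 12**
Reactants: 15; 16, angelic acid
Product: 17, 2-O-TBS target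
Conditions: 16, 2,4,6-Cl3C6H2COCl, Et3N, toluene, rt; then 15, 75 °C (no DMAP)
Reagents that add atoms: angelic acid, C/C=C(/C)C(=O)O
Why: Yamaguchi mixed-anhydride esterification of the only acylable hydroxyl (8-OH; 3-OH is a tertiary hemiketal); DMAP-free conditions avoid angelate → tiglate isomerisation.

**Step 13**
Reactants: 17
Product: 18, 2β-hydroxy-1-desoxyniveusin A (target)
Conditions: HF·pyridine, pyridine, THF, 0 °C → rt
Reagents that add atoms: none
Why: Buffered fluoride desilylation; the angelate, α-methylene lactone and hemiketal tolerate it and no stereocentre is touched.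

## Compound list

1 | 2-bromo-3-methylfuran | Cc1ccoc1Br | starting material
2 | (R)-mevalonolactone | C[C@@]1(O)CCOC(=O)C1 | starting material
3 | (3R)-3,5-dihydroxy-3-methyl-1-(3-methylfuran-2-yl)pentan-1-one | Cc1ccoc1C(=O)C[C@](C)(O)CCO | intermediate
4 | (1S,3R)-3-methyl-1-(3-methylfuran-2-yl)pentane-1,3,5-triol | Cc1ccoc1[C@@H](O)C[C@](C)(O)CCO | intermediate
5 | (4S,6S)-4-hydroxy-4-methyl-6-(3-methylfuran-2-yl)oxan-2-one | Cc1ccoc1[C@@H]1C[C@](C)(O)CC(=O)O1 | intermediate
6 | 3,3,3-triethoxyprop-1-yne | C#CC(OCC)(OCC)OCC | starting material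
7 | (6S,8S)-1,1,1-triethoxy-6,8-dihydroxy-6-methyl-8-(3-methylfuran-2-yl)oct-2-yn-4-one | Cc1ccoc1[C@@H](O)C[C@](C)(O)CC(=O)C#CC(OCC)(OCC)OCC | intermediate
8 | 8-O-TBS ether of 7 | Cc1ccoc1[C@@H](O[Si](C)(C)C(C)(C)C)C[C@](C)(O)CC(=O)C#CC(OCC)(OCC)OCC | intermediate
9 | ethyl (4R,6R,8S)-8-(TBSO)-4,6-dihydroxy-6-methyl-8-(3-methylfuran-2-yl)oct-2-ynoate | Cc1ccoc1[C@@H](O[Si](C)(C)C(C)(C)C)C[C@](C)(O)C[C@@H](O)C#CC(=O)OCC | intermediate
10 | 4-O-TES ether of 9 | Cc1ccoc1[C@@H](O[Si](C)(C)C(C)(C)C)C[C@](C)(O)C[C@@H](O[Si](CC)(CC)CC)C#CC(=O)OCC | intermediate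
11 | formaldehyde (as paraformaldehyde) | C=O | starting material
12 | ethyl (2Z,4R,6R,8S)-8-(TBSO)-6-hydroxy-2-(hydroxymethyl)-6-methyl-8-(3-methylfuran-2-yl)-4-(TESO)oct-2-enoate | Cc1ccoc1[C@@H](O[Si](C)(C)C(C)(C)C)C[C@](C)(O)C[C@@H](O[Si](CC)(CC)CC)/C=C(/CO)C(=O)OCC | intermediate
13 | ethyl (2E,4R,6R,8S)-2-(bromomethyl)-8-(TBSO)-6-hydroxy-6-methyl-8-(3-methylfuran-2-yl)-4-(TESO)oct-2-enoate | Cc1ccoc1[C@@H](O[Si](C)(C)C(C)(C)C)C[C@](C)(O)C[C@@H](O[Si](CC)(CC)CC)/C=C(/CBr)C(=O)OCC | intermediate
14 | spiroketal lactol (1,6-dioxaspiro[4.4]non-8-en-7-ol) bromide, mixture at spiro/lactol carbons | OC1OC2(C(C)=C1)O[C@](C)(C[C@@H](O[Si](CC)(CC)CC)/C=C(/CBr)C(=O)OCC)C[C@@H]2O[Si](C)(C)C(C)(C)C | intermediate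
15 | 2-O-TBS-8-O-desangeloyl target | C=C1C(=O)O[C@@H]2/C=C(/C)[C@]3(O)O[C@](C)(C[C@@H](O)[C@@H]12)C[C@@H]3O[Si](C)(C)C(C)(C)C | intermediate
16 | angelic acid, (Z)-2-methylbut-2-enoic acid | C/C=C(/C)C(=O)O | starting material
17 | 2-O-TBS target | C=C1C(=O)O[C@@H]2/C=C(/C)[C@]3(O)O[C@](C)(C[C@@H](OC(=O)/C(C)=C\C)[C@@H]12)C[C@@H]3O[Si](C)(C)C(C)(C)C | intermediate
18 | 2β-hydroxy-1-desoxyniveusin A | C=C1C(=O)O[C@@H]2/C=C(/C)[C@]3(O)O[C@](C)(C[C@@H](OC(=O)/C(C)=C\C)[C@@H]12)C[C@@H]3O | target

## Summary

Total steps: 13. Longest linear sequence: 13 (fully linear from 1 and 2; 6, 11 and 16 are bought).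

**Steps most likely to fail, with fallbacks**

1. **Step 11 (Cr-mediated macrocyclisation).** Risks are strain in closing the bridged ten-membered ring, the wrong C6/C7 diastereomer, and reduction or oligomerisation. Fallback: form the lactone intermolecularly by Cr-mediated allylation of (Z)-3-iodobut-2-enal with a furan-free bromide carrying a C2-OTBS/C3-aldehyde arm. Then close the ring at C3–C4 by intramolecular Ni/Cr (NHK) coupling and oxidise C3-OH to the ketone, which hemiketalises with 10-OH.

2. **Step 8 (hydroalumination/formaldehyde trapping).** Risks are over-reduction of the ester, poor trapping by CH2O, and interference from the free tertiary alkoxide. Fallback: introduce C12 rather than C13 last. Open lactone 5 with the acetylide of TBS propargyl ether; after the same ATH, use hydroxyl-directed Red-Al/I2 to make the C11 vinyl iodide, then Pd-catalysed alkoxycarbonylation (CO, MeOH), desilylation and Appel bromination.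

3. **Step 10 (oxidative furan opening/spiroketalisation).** Risks are competing bromination or hydrolysis of the allylic bromide and Z→E isomerisation of the open enal. Fallback: drop the furan. Add the (Z)-vinyllithium from TBS-protected (Z)-3-iodobut-2-en-1-ol to a C2-silyloxy γ-lactone (C3 carbonyl, C10 ring oxygen) to form the THF hemiketal directly (stored as its methyl ketal), and unveil the Z-enal by allylic oxidation (MnO2) immediately before cyclisation.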